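**Retrosynthetic overview**

1. Atoms are named by verticillane numbers: C1 = ring CH that carries the bridge, C15 = CMe2, C11=C12 = ring-fusion alkene, C10 and C18 = ketone carbons, C9 = CH between them, C7=C8 = E-alkene, C6 = CHOAc, C4=C20 = exo-methylene.
2. Late bonds: the C6 acetate; C9–C18 by transannular Dieckmann closure (five-membered enedione ring, C9 fixed by the bridge); C3–C4 by B-alkyl Suzuki–Miyaura macrocyclisation (12-membered ring); C9–C10 by vinylogous aldol condensation of a butenolide with a C4–C9 enal (C6 by catalytic allylboration, 7E by SeO2 oxidation).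
3. Key disconnection C1–C15: lactone-enolate (Ireland–Claisen) rearrangement of a spiro bis-lactone. Its C12–O bond is a temporary tether, absent from the target and cleaved in the same step, that closes the cyclohexene ring and relays the C12 configuration to C1.
4. Enabling feature: in the cyclohexene ring (C1, C14, C13, C12, C11, C15) the bond C1–C15 is allylic to the tetrasubstituted C11=C12 alkene, C1 bears C2 and C12 bears the C18 carbonyl. C2(=O)–C1–C15–C11=C12 is therefore a γ,δ-unsaturated acid retron, and the C10/C18 oxygens can be held as a γ-lactone spiro-fused at C12.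
5. Ring order: γ-lactone → spiro δ-lactone → cyclohexene fused to a butenolide (key step) → 12-membered ring → cyclopentenedione.

Key step: step 6

Remark (assumption): in steps 4 and 9 the antipode named for the chiral reagent or catalyst is the one expected from published models for the configuration shown; if a trial run showed the opposite sense, the other commercial antipode would be used and nothing else would change.

**Route**

Step 1
Reactants: 1 diethyl succinate; 2 acetone
Product: 3 3-(ethoxycarbonyl)-4-methylpent-3-enoic acid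
Conditions: KOtBu, tBuOH, reflux; then aq. HCl
Reagents that add atoms: none
Why: Stobbe condensation: the aldol adduct lactonises and the paraconate ring opens by E1cB elimination, which leaves the ester on the alkylidene carbon (future C10) and the free acid on the CH2 arm (future C18).

Step 2
Reactants: 3 3-(ethoxycarbonyl)-4-methylpent-3-enoic acid
Product: 5 4-(propan-2-ylidene)oxolan-2-one, via hydroxy acid 4 (not isolated)
Conditions: LiBH4, THF–MeOH, 0 → 40 °C; then 2 M HCl, rt
Reagents that add atoms: none
Why: Chemoselective borohydride reduction of the half ester (the lithium carboxylate is inert and the fully substituted β-carbon blocks 1,4-reduction) followed by acid lactonisation should give the β-alkylidene γ-lactone, the standard conversion of Stobbe half esters into butyrolactones.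

Step 3
Reactants: 5 4-(propan-2-ylidene)oxolan-2-one; 6 methyl 4-iodobutanoate
Product: 7 methyl 4-[2-oxo-4-(propan-2-ylidene)oxolan-3-yl]butanoate (racemic)
Conditions: LiN(iPr)2, THF, –78 °C; then 6, DMPU, –78 → –30 °C
Reagents that add atoms: none
Why: α-Alkylation of the lactone dienolate with a primary iodide; attack at the γ-terminus would create a quaternary carbon and is not expected, and the new stereocentre (C12) may stay racemic because it is planarised again in step 4.

Step 4
Reactants: 7 methyl 4-[2-oxo-4-(propan-2-ylidene)oxolan-3-yl]butanoate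
Product: 8 methyl 4-[(3S)-3-hydroxy-2-oxo-4-(propan-2-ylidene)oxolan-3-yl]butanoate
Conditions: KN(SiMe3)2, THF, –78 °C; (+)-(camphorsulfonyl)oxaziridine, –78 °C; AcOH
Reagents that add atoms: (+)-(camphorsulfonyl)oxaziridine, CC1(C)C2CCC13CS(=O)(=O)N4OC34C2
Why: Asymmetric enolate hydroxylation with an enantiopure N-sulfonyloxaziridine: the allylic lactone CH is several pK units more acidic than the side-chain ester CH2 and gives a cyclic dienolate of fixed geometry whose faces are distinguished by the reagent, which sets (S)-C12 as the tertiary alcohol.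

Step 5
Reactants: 8 methyl 4-[(3S)-3-hydroxy-2-oxo-4-(propan-2-ylidene)oxolan-3-yl]butanoate
Product: 9 (5S)-4-(propan-2-ylidene)-2,6-dioxaspiro[4.5]decane-1,7-dione
Conditions: camphorsulfonic acid (cat.), toluene, 4 Å molecular sieves, 80 °C
Reagents that add atoms: none
Why: Acid-catalysed lactonisation of the tertiary alcohol onto the methyl ester closes the six-membered δ-lactone without touching the stereocentre, since ionisation at C12 is disfavoured by the adjacent lactone carbonyl.

Step 6
Reactants: 9 (5S)-4-(propan-2-ylidene)-2,6-dioxaspiro[4.5]decane-1,7-dione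
Product: 12 (5R)-4,4-dimethyl-1-oxo-1,3,4,5,6,7-hexahydro-2-benzofuran-5-carboxylic acid, via silyl ketene acetal 10 (not isolated), via trimethylsilyl ester 11 (not isolated)
Conditions: Me3SiCl, Et3N, LiN(iPr)2, THF, –78 °C; then toluene, 100 °C; then 1 M HCl, THF
Reagents that add atoms: none
Why: Kinetic deprotonation of the only enolisable position (the δ-lactone CH2; the γ-lactone has no α-hydrogen) with in situ silylation gives the endocyclic silyl ketene acetal, which on warming should undergo a [3,3]-sigmatropic Ireland–Claisen rearrangement through a boat-like (bicyclo[2.2.2]-type) transition state in which C1 bonds to C15, the C12–O tether breaks and the isopropylidene π bond shifts to C11=C12, now conjugated with the butenolide carbonyl. The closest known reaction type is the silyl ketene acetal Claisen rearrangement of six-membered lactones that carry an alkenyl group on the carbinol carbon (6-alkenyl δ-lactones and 6-alkenyl-1,4-dioxan-2-ones), which gives cyclohex-3-ene- or dihydropyran-carboxylic acids. The cyclohexene ring is closed by the new C1–C15 σ bond while the six-membered lactone opens, so a six-membered lactone is exchanged for a six-membered carbocycle and no ring-size penalty is paid. The only new stereocentre, C1, is controlled by the spiro carbinol C12: the tether lets the enolate carbon reach the alkene terminus only on the lactone face that carries the alkenyl arm, so (S)-C12 is transferred to (R)-C1 with loss of the C12 stereocentre, and C15 (two methyl groups) is not stereogenic. The step needs site selectivity in enolisation and in the allyl terminus attacked; both are secured because there is one enolisable CH2 and one alkene, and because the spiro γ-lactone holds the exocyclic alkene coplanar with the C12–C18 bond, which is the geometry of the boat transition state.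

Step 7
Reactants: 12 (5R)-4,4-dimethyl-1-oxo-1,3,4,5,6,7-hexahydro-2-benzofuran-5-carboxylic acid
Product: 14 (5R)-4,4-dimethyl-1-oxo-1,3,4,5,6,7-hexahydro-2-benzofuran-5-carbaldehyde, via acid chloride 13 (not isolated)
Conditions: (COCl)2, DMF (cat.), CH2Cl2, 0 °C → rt; then LiAlH(OtBu)3, THF, –78 °C
Reagents that add atoms: none
Why: Acid chloride formation and reduction with the hindered alkoxyaluminium hydride should stop at the aldehyde, leave the butenolide intact at –78 °C and use no base that could epimerise C1.

Step 8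
Reactants: 14 (5R)-4,4-dimethyl-1-oxo-1,3,4,5,6,7-hexahydro-2-benzofuran-5-carbaldehyde
Product: 15 (5S)-5-ethenyl-4,4-dimethyl-4,5,6,7-tetrahydro-2-benzofuran-1(3H)-one
Conditions: Zn, CH2Br2, TiCl4, THF/CH2Cl2, 0 °C → rt
Reagents that add atoms: dibromomethane, BrCBr
Why: Takai–Lombardo methylenation is non-basic, so the hindered α-branched aldehyde should give the vinyl group (C2=C3) without epimerisation at C1, without deprotonation of the butenolide CH2 and without attack on the lactone carbonyl (the descriptor changes from R to S only because the priorities change).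

Step 9
Reactants: 16 3-methylbut-2-enal; 17 2-(2-bromoprop-2-en-1-yl)-4,4,5,5-tetramethyl-1,3,2-dioxaborolane
Product: 18 (4S)-6-bromo-2-methylhepta-2,6-dien-4-ol
Conditions: (S)-TRIP [(S)-3,3′-bis(2,4,6-triisopropylphenyl)-1,1′-binaphthyl-2,2′-diyl hydrogen phosphate] (5 mol %), toluene, –30 °C; aqueous work-up
Reagents that add atoms: none
Why: Chiral phosphoric acid-catalysed allylboration through a closed chair transition state gives 1,2-addition only, and the (S)-acid is expected to direct the 2-bromoallyl group to the Si face of the enal, which sets (S)-C6.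

Step 10
Reactants: 18 (4S)-6-bromo-2-methylhepta-2,6-dien-4-ol
Product: 19 tert-butyl{[(4S)-6-bromo-2-methylhepta-2,6-dien-4-yl]oxy}dimethylsilane
Conditions: TBSCl, imidazole, DMF, rt
Reagents that add atoms: tert-butyl(chloro)dimethylsilane, CC(C)(C)[Si](C)(C)Cl
Why: Standard silylation; the TBS ether should survive the oxidation, silyl triflate, amine, borane, palladium and amide base steps that follow and is removed by fluoride at the end.

Step 11
Reactants: 19 tert-butyl{[(4S)-6-bromo-2-methylhepta-2,6-dien-4-yl]oxy}dimethylsilane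
Product: 20 (2E,4S)-6-bromo-4-{[tert-butyl(dimethyl)silyl]oxy}-2-methylhepta-2,6-dien-1-ol
Conditions: SeO2 (cat.), tBuOOH, salicylic acid (cat.), CH2Cl2, rt
Reagents that add atoms: tert-butyl hydroperoxide, CC(C)(C)OO; selenium dioxide, O=[Se]=O
Why: SeO2 allylic oxidation (ene reaction then [2,3]-sigmatropic shift) attacks the E-methyl group at the more substituted alkene terminus, so the CH2OH group ends trans to the C6 side chain (7E), while the 2-bromoalkene is deactivated.

Step 12
Reactants: 20 (2E,4S)-6-bromo-4-{[tert-butyl(dimethyl)silyl]oxy}-2-methylhepta-2,6-dien-1-ol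
Product: 21 (2E,4S)-6-bromo-4-{[tert-butyl(dimethyl)silyl]oxy}-2-methylhepta-2,6-dienal
Conditions: Dess–Martin periodinane, pyridine, CH2Cl2, 0 °C
Reagents that add atoms: none
Why: Dess–Martin oxidation of the primary allylic alcohol to the enal under buffered conditions that should not isomerise the alkene.

Step 13
Reactants: 15 (5S)-5-ethenyl-4,4-dimethyl-4,5,6,7-tetrahydro-2-benzofuran-1(3H)-one; 21 (2E,4S)-6-bromo-4-{[tert-butyl(dimethyl)silyl]oxy}-2-methylhepta-2,6-dienal
Product: 24 (3Z,5S)-3-[(2E,4S)-6-bromo-4-{[tert-butyl(dimethyl)silyl]oxy}-2-methylhepta-2,6-dien-1-ylidene]-5-ethenyl-4,4-dimethyl-4,5,6,7-tetrahydro-2-benzofuran-1(3H)-one, via 2-silyloxyfuran 22 (not isolated), via aldol silyl ether 23 (not isolated)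
Conditions: TBSOTf, iPr2NEt, CH2Cl2, –78 °C; 21, –78 °C; then DBU, –78 °C → rt
Reagents that add atoms: none
Why: One-pot vinylogous Mukaiyama aldol–elimination: the butenolide is silylated to the 2-silyloxyfuran, which adds through its γ-carbon (C10) to the activated enal in a 1,2-sense, and DBU then eliminates silanol (E1cB) to the dienyl enol lactone, expected as the Z isomer that keeps the chain away from the gem-dimethyl group (either isomer converges in step 14).

Step 14
Reactants: 24 the ylidene-butenolide of step 13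
Product: 25 methyl (4S)-2-[(3E,5S)-7-bromo-5-{[tert-butyl(dimethyl)silyl]oxy}-3-methylocta-3,7-dienoyl]-4-ethenyl-3,3-dimethylcyclohex-1-ene-1-carboxylate
Conditions: MeOH, Et3N, DMAP (cat.), CH2Cl2, 0 °C → rt
Reagents that add atoms: methanol, CO
Why: Amine-catalysed methanolysis of the enol lactone, an activated enol ester: the liberated dienol should ketonise at the α-carbon (C9) to the β,γ-unsaturated ketone with the 7E alkene intact, and the amine is too weak a base to enolise that ketone, so Claisen closure to the dione does not start before the macrocycle exists.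

Step 15
Reactants: 25 the keto ester of step 14
Product: 27 methyl (1R,6S,7E)-6-{[tert-butyl(dimethyl)silyl]oxy}-8,15,15-trimethyl-4-methylidene-10-oxobicyclo[9.3.1]pentadeca-7,11-diene-12-carboxylate, via B-alkyl-9-BBN adduct 26 (not isolated)
Conditions: 9-BBN, THF, rt; then PdCl2(dppf) (10 mol %), AsPh3, K3PO4, THF/DMF/H2O, 45 °C, slow addition to 2 mM
Reagents that add atoms: none
Why: 9-BBN should add only to the monosubstituted alkene (the 2-bromoalkene, the tri- and tetrasubstituted alkenes and the hindered conjugated ketone react much more slowly), and intramolecular B-alkyl Suzuki–Miyaura coupling under high dilution joins C3 to C4 and closes the 12-membered ring, a ring closure type established for bicyclo[9.3.1] terpenoid cores and helped here by the two arms flanking the gem-dimethyl carbon.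

Step 16
Reactants: 27 the macrocyclic keto ester of step 15
Product: 28 (1R,6S,9S,7E)-6-O-TBS ether of deacetyl-cespitularin K (tricyclic enedione, C9 bonded to C10 and C18)
Conditions: LiN(SiMe3)2, THF, –78 → 0 °C; AcOH, –78 °C
Reagents that add atoms: none
Why: Dieckmann-type closure: the lithium enolate of the C10 ketone (only C9 can be deprotonated) attacks the C18 methyl ester across the ring in a 5-exo-trig acylation, and C9 can only bond on the face of the new five-membered ring already spanned by the bridge, which gives (9S); the cold acidic quench avoids retro-Claisen opening.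

Step 17
Reactants: 28 the TBS ether of step 16
Product: 29 deacetyl-cespitularin K (C6 alcohol; 1R,6S,9S,7E)
Conditions: HF·pyridine, THF, 0 °C → rt
Reagents that add atoms: none
Why: Acidic fluoride desilylation avoids the basic conditions that could enolise C9 of the enedione.

Step 18
Reactants: 29 deacetyl-cespitularin K
Product: 30 Cespitularin K
Conditions: Ac2O, pyridine, CH2Cl2, 0 °C → rt
Reagents that add atoms: acetic anhydride, CC(=O)OC(C)=O
Why: Acetylation of the secondary allylic alcohol under weakly basic conditions that should not enolise the enedione.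

**Compound list**

1 | diethyl succinate | CCOC(=O)CCC(=O)OCC | starting material
2 | acetone | CC(C)=O | starting material
3 | 3-(ethoxycarbonyl)-4-methylpent-3-enoic acid | CCOC(=O)C(=C(C)C)CC(=O)O | intermediate
4 | 3-(hydroxymethyl)-4-methylpent-3-enoic acid | OCC(=C(C)C)CC(=O)O | intermediate
5 | 4-(propan-2-ylidene)oxolan-2-one | O=C1CC(=C(C)C)CO1 | intermediate
6 | methyl 4-iodobutanoate | COC(=O)CCCI | starting material
7 | methyl 4-[2-oxo-4-(propan-2-ylidene)oxolan-3-yl]butanoate (racemic) | COC(=O)CCCC1C(=O)OCC1=C(C)C | intermediate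
8 | methyl 4-[(3S)-3-hydroxy-2-oxo-4-(propan-2-ylidene)oxolan-3-yl]butanoate | O=C1OCC(=C(C)C)[C@@]1(O)CCCC(=O)OC | intermediate
9 | (5S)-4-(propan-2-ylidene)-2,6-dioxaspiro[4.5]decane-1,7-dione | O=C1OCC(=C(C)C)[C@@]12CCCC(=O)O2 | intermediate
10 | (5S)-4-(propan-2-ylidene)-7-(trimethylsilyloxy)-2,6-dioxaspiro[4.5]dec-7-en-1-one | O=C1OCC(=C(C)C)[C@@]12CCC=C(O[Si](C)(C)C)O2 | intermediate
11 | trimethylsilyl (5R)-4,4-dimethyl-1-oxo-1,3,4,5,6,7-hexahydro-2-benzofuran-5-carboxylate | CC1(C)[C@H](C(=O)O[Si](C)(C)C)CCC2=C1COC2=O | intermediate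
12 | (5R)-4,4-dimethyl-1-oxo-1,3,4,5,6,7-hexahydro-2-benzofuran-5-carboxylic acid | CC1(C)[C@H](C(=O)O)CCC2=C1COC2=O | intermediate
13 | (5R)-4,4-dimethyl-1-oxo-1,3,4,5,6,7-hexahydro-2-benzofuran-5-carbonyl chloride | CC1(C)[C@H](C(=O)Cl)CCC2=C1COC2=O | intermediate
14 | (5R)-4,4-dimethyl-1-oxo-1,3,4,5,6,7-hexahydro-2-benzofuran-5-carbaldehyde | CC1(C)[C@H](C=O)CCC2=C1COC2=O | intermediate
15 | (5S)-5-ethenyl-4,4-dimethyl-4,5,6,7-tetrahydro-2-benzofuran-1(3H)-one | CC1(C)[C@H](C=C)CCC2=C1COC2=O | intermediate
16 | 3-methylbut-2-enal | CC(C)=CC=O | starting material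
17 | 2-(2-bromoprop-2-en-1-yl)-4,4,5,5-tetramethyl-1,3,2-dioxaborolane | C=C(Br)CB1OC(C)(C)C(C)(C)O1 | starting material
18 | (4S)-6-bromo-2-methylhepta-2,6-dien-4-ol | CC(C)=C[C@@H](O)CC(Br)=C | intermediate
19 | tert-butyl{[(4S)-6-bromo-2-methylhepta-2,6-dien-4-yl]oxy}dimethylsilane | CC(C)=C[C@@H](O[Si](C)(C)C(C)(C)C)CC(Br)=C | intermediate
20 | (2E,4S)-6-bromo-4-{[tert-butyl(dimethyl)silyl]oxy}-2-methylhepta-2,6-dien-1-ol | OC/C(C)=C/[C@@H](O[Si](C)(C)C(C)(C)C)CC(Br)=C | intermediate
21 | (2E,4S)-6-bromo-4-{[tert-butyl(dimethyl)silyl]oxy}-2-methylhepta-2,6-dienal | O=C/C(C)=C/[C@@H](O[Si](C)(C)C(C)(C)C)CC(Br)=C | intermediate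
22 | tert-butyl{[(5S)-5-ethenyl-4,4-dimethyl-4,5,6,7-tetrahydro-2-benzofuran-1-yl]oxy}dimethylsilane | CC1(C)[C@H](C=C)CCc2c1coc2O[Si](C)(C)C(C)(C)C | intermediate
23 | (5S)-3-[(2E,4S)-6-bromo-1,4-bis{[tert-butyl(dimethyl)silyl]oxy}-2-methylhepta-2,6-dien-1-yl]-5-ethenyl-4,4-dimethyl-4,5,6,7-tetrahydro-2-benzofuran-1(3H)-one (mixture at the two new centres) | CC1(C)[C@H](C=C)CCC2=C1C(OC2=O)C(O[Si](C)(C)C(C)(C)C)/C(C)=C/[C@@H](O[Si](C)(C)C(C)(C)C)CC(Br)=C | intermediate
24 | (3Z,5S)-3-[(2E,4S)-6-bromo-4-{[tert-butyl(dimethyl)silyl]oxy}-2-methylhepta-2,6-dien-1-ylidene]-5-ethenyl-4,4-dimethyl-4,5,6,7-tetrahydro-2-benzofuran-1(3H)-one | CC1(C)[C@H](C=C)CCC2=C1/C(=C/C(C)=C/[C@@H](O[Si](C)(C)C(C)(C)C)CC(Br)=C)OC2=O | intermediate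
25 | methyl (4S)-2-[(3E,5S)-7-bromo-5-{[tert-butyl(dimethyl)silyl]oxy}-3-methylocta-3,7-dienoyl]-4-ethenyl-3,3-dimethylcyclohex-1-ene-1-carboxylate | COC(=O)C1=C(C(=O)C/C(C)=C/[C@@H](O[Si](C)(C)C(C)(C)C)CC(Br)=C)C(C)(C)[C@H](C=C)CC1 | intermediate
26 | methyl (4R)-4-[2-(9-borabicyclo[3.3.1]nonan-9-yl)ethyl]-2-[(3E,5S)-7-bromo-5-{[tert-butyl(dimethyl)silyl]oxy}-3-methylocta-3,7-dienoyl]-3,3-dimethylcyclohex-1-ene-1-carboxylate | COC(=O)C1=C(C(=O)C/C(C)=C/[C@@H](O[Si](C)(C)C(C)(C)C)CC(Br)=C)C(C)(C)[C@H](CCB2C3CCCC2CCC3)CC1 | intermediate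
27 | methyl (1R,6S,7E)-6-{[tert-butyl(dimethyl)silyl]oxy}-8,15,15-trimethyl-4-methylidene-10-oxobicyclo[9.3.1]pentadeca-7,11-diene-12-carboxylate | COC(=O)C1=C2C(=O)C/C(C)=C/[C@@H](O[Si](C)(C)C(C)(C)C)CC(=C)CC[C@H](CC1)C2(C)C | intermediate
28 | (1R,6S,9S,7E)-6-O-TBS ether of deacetyl-cespitularin K (tricyclic enedione) | C=C1CC[C@@H]2CCC3=C(C(=O)[C@H](C3=O)/C(C)=C/[C@@H](O[Si](C)(C)C(C)(C)C)C1)C2(C)C | intermediate
29 | deacetyl-cespitularin K (1R,6S,9S,7E; C6 alcohol) | C=C1CC[C@@H]2CCC3=C(C(=O)[C@H](C3=O)/C(C)=C/[C@@H](O)C1)C2(C)C | intermediate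
30 | Cespitularin K | C=C1CC[C@@H]2CCC3=C(C(=O)[C@H](C3=O)/C(C)=C/[C@@H](OC(C)=O)C1)C2(C)C | target

**Step count and risks**

Total: 18 steps. Longest linear sequence: 14 steps (steps 1–8 and 13–18); the enal 21 is made in 4 steps (steps 9–12).

Steps most likely to fail:

Step 6. The boat transition state that builds the quaternary carbon may be reached too slowly, so that the silyl ketene acetal is lost by C-silylation, ketene extrusion or hydrolysis before it rearranges. The fallback replaces the anionic ketene acetal by a neutral cyclic enol ether and sets out from 9. The less hindered δ-lactone carbonyl is half-reduced (iBu2AlH, CH2Cl2, –78 °C) to the lactol (5S)-7-hydroxy-4-(propan-2-ylidene)-2,6-dioxaspiro[4.5]decan-1-one F1. Dehydration (MsCl, Et3N, 0 °C → 40 °C) gives the enol ether (5S)-4-(propan-2-ylidene)-2,6-dioxaspiro[4.5]dec-7-en-1-one F2. Thermal Claisen rearrangement of this 2-alkenyl-3,4-dihydro-2H-pyran (o-xylene, 170 °C, sealed tube), the known route from such pyrans to cyclohex-3-ene carbaldehydes, should deliver the aldehyde directly, and the route is re-joined at 14.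

Step 15. Oligomerisation and protodeboronation may outrun closure of the 12-membered ring, or the borane may reduce the ketone during hydroboration. The fallback inverts the order of the two unions, sets out from 15 and re-joins at 27. Compound 15 is hydroborated (9-BBN) to the B-alkyl-9-BBN adduct of 15 F3 and coupled intermolecularly with the vinyl bromide 20 (PdCl2(dppf), AsPh3, K3PO4). This gives (5R)-5-[(5S,6E)-5-{[tert-butyl(dimethyl)silyl]oxy}-8-hydroxy-7-methyl-3-methylideneoct-6-en-1-yl]-4,4-dimethyl-4,5,6,7-tetrahydro-2-benzofuran-1(3H)-one F4, and Dess–Martin oxidation gives the corresponding 8-oxo enal F5. The ring is then closed at C9–C10 by intramolecular vinylogous Mukaiyama aldol–elimination under high dilution (TBSOTf, iPr2NEt, then DBU), through the tethered 2-silyloxyfuran enal F6 and the macrocyclic aldol silyl ether F7, to the macrocyclic ylidene-butenolide F8. Methanolysis as in step 14 then gives 27.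

Step 4. Oxygen transfer to the flat lactone dienolate may show poor facial selectivity, or the side-chain ester may be enolised in competition. The fallback gives up asymmetric induction and sets out from 7. Hydroxylation with achiral 3-phenyl-2-(phenylsulfonyl)oxaziridine (KN(SiMe3)2, THF, –78 °C) gives racemic methyl 4-[3-hydroxy-2-oxo-4-(propan-2-ylidene)oxolan-3-yl]butanoate F9. Lactonisation as in step 5 gives racemic 4-(propan-2-ylidene)-2,6-dioxaspiro[4.5]decane-1,7-dione F10. The enantiomers of this rigid spiro bis-lactone are separated by preparative chromatography on a chiral stationary phase; the (5S) enantiomer is 9, where the route is re-joined, and the stereospecific step 6 then carries the configuration forward.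

**Further compounds**

F1 | step 6 | (5S)-7-hydroxy-4-(propan-2-ylidene)-2,6-dioxaspiro[4.5]decan-1-one | O=C1OCC(=C(C)C)[C@@]12CCCC(O)O2
F2 | step 6 | (5S)-4-(propan-2-ylidene)-2,6-dioxaspiro[4.5]dec-7-en-1-one | O=C1OCC(=C(C)C)[C@@]12CCC=CO2
F3 | step 15 | (5R)-5-[2-(9-borabicyclo[3.3.1]nonan-9-yl)ethyl]-4,4-dimethyl-4,5,6,7-tetrahydro-2-benzofuran-1(3H)-one | CC1(C)[C@H](CCB3C4CCCC3CCC4)CCC2=C1COC2=O
F4 | step 15 | (5R)-5-[(5S,6E)-5-{[tert-butyl(dimethyl)silyl]oxy}-8-hydroxy-7-methyl-3-methylideneoct-6-en-1-yl]-4,4-dimethyl-4,5,6,7-tetrahydro-2-benzofuran-1(3H)-one | CC1(C)[C@H](CCC(=C)C[C@H](O[Si](C)(C)C(C)(C)C)/C=C(\C)CO)CCC2=C1COC2=O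
F5 | step 15 | (5R)-5-[(5S,6E)-5-{[tert-butyl(dimethyl)silyl]oxy}-7-methyl-3-methylidene-8-oxooct-6-en-1-yl]-4,4-dimethyl-4,5,6,7-tetrahydro-2-benzofuran-1(3H)-one | CC1(C)[C@H](CCC(=C)C[C@H](O[Si](C)(C)C(C)(C)C)/C=C(\C)C=O)CCC2=C1COC2=O
F6 | step 15 | 2-silyloxyfuran of F5 (1-{[tert-butyl(dimethyl)silyl]oxy}-4,5,6,7-tetrahydro-2-benzofuran carrying the same enal chain) | CC1(C)[C@H](CCC(=C)C[C@H](O[Si](C)(C)C(C)(C)C)/C=C(\C)C=O)CCc2c1coc2O[Si](C)(C)C(C)(C)C
F7 | step 15 | macrocyclic aldol silyl ether (C9–C10 bond formed, C9 OTBS, C10–O–C18 butenolide; mixture at C9 and C10) | CC1(C)[C@@H]2CCC(=C)C[C@H](O[Si](C)(C)C(C)(C)C)/C=C(C)/C(O[Si](C)(C)C(C)(C)C)C3OC(=O)C(CC2)=C13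
F8 | step 15 | macrocyclic ylidene-butenolide (C9=C10 enol lactone, lactone oxygen between C10 and C18) | CC1(C)[C@@H]2CCC(=C)C[C@H](O[Si](C)(C)C(C)(C)C)/C=C(C)/C=C3OC(=O)C(CC2)=C13
F9 | step 4 | methyl 4-[3-hydroxy-2-oxo-4-(propan-2-ylidene)oxolan-3-yl]butanoate (racemic) | COC(=O)CCCC1(O)C(=O)OCC1=C(C)C
F10 | step 4 | 4-(propan-2-ylidene)-2,6-dioxaspiro[4.5]decane-1,7-dione (racemic) | O=C1OCC(=C(C)C)C12CCCC(=O)O2
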